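**Plan**

1. Numbering used throughout: ethyl C1–C2 on quaternary C3; phenylbutadienyl C4–C7 on C3; cyclohexene C3–C8=C9(CH3)–C10–C14–C15; cyclopentene C10–C11(CH3)–C12=C13(CH3)–C14; C15 carries CH3 and carboxyl C16; β is the face of the C15 methyl.
2. The retrosynthesis first cuts C11–C12 and C12=C13. The cyclopentene has a methyl-bearing C13 doubly bonded to C12, and C12 is joined to the methyl-bearing methine C11 on ring carbon C10; this is what an alkylidene carbene (C12) made from a C14 acetyl group leaves when it inserts into a C–H bond of a C10 ethyl group.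
3. Further cuts: C16 acid to alcohol; C4=C5 by lactol olefination (C4 and C16 tied as a cis γ-lactone); C3–ethyl; C9–methyl (enol triflate); C10–ethyl; C14–C13 (conjugate addition); C3–C8 with C14–C15 (Diels–Alder).
4. Forward: the Diels–Alder reaction makes the cyclohexene; lactonisation adds a temporary second ring that is opened when the chain is joined at C4; C16 is then raised to an ester so that it bears no hydrogen; the carbene insertion closes the cyclopentene.
5. Stereochemistry: C15 from the catalytic asymmetric Diels–Alder reaction; C14 from cuprate addition to the convex face of the cis-lactone; C10 from trans enolate alkylation; C3 from alkylation of the lactone enolate with the cis fusion kept; C11 from the insertion.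

Key step: step 15

Assumption: the (S)-oxazaborolidinium catalyst of step 2 is taken to shield the face of enal 3 that leads to the C15 configuration drawn; should it induce the opposite sense, its (R)-enantiomer is used with no other change.

**Route**

Step 1
Reactants: 1 but-3-en-2-one (methyl vinyl ketone)
Product: 2 2-(triisopropylsilyloxy)buta-1,3-diene
Conditions: iPr3SiOSO2CF3, Et3N, Et2O, 0 °C → rt
Reagents that add atoms: triisopropylsilyl trifluoromethanesulfonate, CC(C)[Si](C(C)C)(C(C)C)OS(=O)(=O)C(F)(F)F
Why: O-silylation of the enone under soft enolisation (silyl enol ether formation) gives the 2-silyloxydiene, the triisopropylsilyl group being chosen so that the enol ether survives the acid catalyst of step 2 and the alkoxide of step 3.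

Step 2
Reactants: 2 2-(triisopropylsilyloxy)buta-1,3-diene; 3 ethyl (E)-3-formylbut-2-enoate
Product: 4 ethyl trans-6-formyl-6-methyl-3-(triisopropylsilyloxy)cyclohex-3-ene-1-carboxylate (C15: CH3 β and CHO α; C3: CO2Et β and H α; enol ether C9=C10)
Conditions: (S)-1-(2-methylphenyl)-3,3-diphenyltetrahydro-1H,3H-pyrrolo[1,2-c][1,3,2]oxazaborole (20 mol %), (CF3SO2)2NH (20 mol %), CH2Cl2, –78 → –40 °C
Reagents that add atoms: none
Why: This is a catalytic enantioselective Diels–Alder reaction of an α-substituted enal under chiral oxazaborolidinium (Lewis acid) activation: the formyl-bound catalyst makes C3 the electrophilic terminus, so the nucleophilic diene CH2 (C8) bonds to C3 and C14 to C15, which places the silyloxy carbon C9 para to the new quaternary centre C15, whose configuration follows from the shielded enal face, while the E geometry of 3 sets formyl and ester trans.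

Step 3
Reactants: 4 the Diels–Alder aldehyde
Product: 6 cis-fused lactone 3a-methyl-6-(triisopropylsilyloxy)-3a,4,7,7a-tetrahydro-2-benzofuran-1(3H)-one (C15–CH3 β; C3–H β; lactone C4(=O)–O–C16H2 on the α face), via hydroxy ester 5 (not isolated)
Conditions: NaBH4, EtOH, –20 °C; then NaOEt (0.3 equiv), 40 °C
Reagents that add atoms: none
Why: Borohydride reduces the aldehyde chemoselectively, and catalytic ethoxide then epimerises C3 through the ester enolate and closes the γ-lactone by transesterification, the cis-fused lactone next to the angular methyl being the thermodynamic sink, which fixes C3–H on the β face.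

Step 4
Reactants: 6 the cis-fused silyloxy lactone
Product: 7 cis-fused enone lactone 3a-methyl-3a,7a-dihydroisobenzofuran-1,6(3H,7H)-dione (C9 ketone; C10=C14; C15–CH3 β; C3–H β)
Conditions: Pd(OAc)2 (1.1 equiv), MeCN, 40 °C
Reagents that add atoms: none
Why: In this Saegusa–Ito oxidation the divalent palladium enolate formed at C10 undergoes β-hydride elimination from C14 only, so the enone C9(=O)–C10=C14 arises with the regiochemistry stored in the Diels–Alder-derived enol ether.

Step 5
Reactants: 7 the cis-fused enone lactone; 8 ethyl vinyl ether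
Product: 9 trimethylsilyl enol ether C9(OSiMe3)=C10 of the lactone carrying a β-(1-ethoxyvinyl) group at C14 (C15–CH3 β; C3–H β)
Conditions: 8, t-BuLi, THF, –78 → 0 °C; CuBr·SMe2 (0.5 equiv), –78 °C; then 7, Me3SiCl, –78 °C; Et3N quench
Reagents that add atoms: ethyl vinyl ether 8, C=COCC; chlorotrimethylsilane, C[Si](C)(C)Cl
Why: This is a Me3SiCl-accelerated conjugate addition of a 1-alkoxyvinyl cuprate (an acetyl anion equivalent): in the cis-fused bicycle C16 is pseudo-axial on the α face and C3–H is axial on the β face, so axial attack at C14 should come from the convex β face, anti to the lactone ring and cis to the C15 methyl, and the enolate is trapped regiospecifically as the C9=C10 silyl enol ether.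

Step 6
Reactants: 9 the silyl enol ether; 10 iodoethane
Product: 11 C9 ketone with C14 β-(1-ethoxyvinyl) and C10 α-ethyl (trans), cis-lactone unchanged
Conditions: BnMe3NF (anhydrous), EtI, 4 Å MS, THF, 0 °C → rt
Reagents that add atoms: iodoethane 10, CCI
Why: Fluoride-induced regiospecific alkylation of a silyl enol ether through its ammonium enolate avoids an alkyllithium that would attack the lactone, and ethylation at C10 should occur anti to the C14 substituent (α face) to give the trans-2,3-disubstituted cyclohexanone, which is also the more stable epimer.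

Step 7
Reactants: 11 the C10-ethyl ketone
Product: 12 enol triflate C9(OSO2CF3)=C8, otherwise as 11
Conditions: KN(SiMe3)2, THF, –78 °C; PhN(SO2CF3)2, –78 → 0 °C
Reagents that add atoms: N-phenylbis(trifluoromethanesulfonimide), O=S(=O)(N(c1ccccc1)S(=O)(=O)C(F)(F)F)C(F)(F)F
Why: Kinetic deprotonation of the ketone at the unhindered C8 methylene (not at tertiary C10–H, nor at the less acidic lactone C3–H) and O-sulfonylation give the enol triflate that fixes the future C8=C9 double bond.

Step 8
Reactants: 12 the enol triflate
Product: 13 C9-methyl cyclohexene lactone (C8=C9; C3–H β; C10 α-ethyl; C14 β-(1-ethoxyvinyl))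
Conditions: MeZnCl, Pd(PPh3)4 (5 mol %), THF, rt
Reagents that add atoms: methylzinc chloride, C[Zn]Cl
Why: Negishi cross-coupling of the alkenyl triflate with a methylzinc reagent at zerovalent palladium (oxidative addition, transmetallation, reductive elimination) installs the C9 methyl under neutral conditions that spare the lactone, the enol ether and the acidic C3–H.

Step 9
Reactants: 13 the C9-methyl lactone; 10 iodoethane
Product: 14 C3 β-ethyl lactone (C3: ethyl β and lactone carbonyl C4 α; otherwise as 13)
Conditions: LiN(iPr)2, THF, –78 °C; EtI, DMPU, –78 → –20 °C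
Reagents that add atoms: iodoethane 10, CCI
Why: In this alkylation of the lactone dienolate at its α-carbon C3 the enolate is planar within the five-membered ring, so iodoethane should approach from the β face opposite the cyclohexene ring and the ethyl group enters cis to the C15 methyl with the cis ring fusion kept, while α-attack leaves the alkene at C8=C9.

Step 10
Reactants: 14 the C3-ethyl lactone
Product: 15 lactol (C4 hemiacetal as an anomer mixture; otherwise as 14)
Conditions: iBu2AlH (1.1 equiv), CH2Cl2, –78 °C; aq. potassium sodium tartrate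
Reagents that add atoms: none
Why: Partial reduction of the lactone with iBu2AlH stops at the aluminium hemiacetal at –78 °C and gives the lactol, in which C4 is at the aldehyde level and C16 at the alcohol level, while the enol ether masks the acetyl group from the hydride.

Step 11
Reactants: 15 the lactol; 16 diethyl [(E)-3-phenylprop-2-en-1-yl]phosphonate
Product: 18 hydroxy ketone: cyclohexene with C3 β-ethyl and α-[(1E,3E)-4-phenylbuta-1,3-dienyl]; C8=C9(CH3); C10 α-ethyl; C14 β-acetyl; C15 β-methyl and α-hydroxymethyl, via enol-ether dienyl alcohol 17 (not isolated)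
Conditions: 16 (3 equiv), KN(SiMe3)2 (3 equiv), THF, –78 °C; then 15, –78 → 40 °C; then 1 M HCl (aq), 0 °C
Reagents that add atoms: diethyl [(E)-3-phenylprop-2-en-1-yl]phosphonate 16, CCOP(=O)(OCC)C/C=C/c1ccccc1; water, O
Why: In this Horner–Wadsworth–Emmons olefination of the lactol through its open hydroxy aldehyde the allylic phosphonate anion adds at its α-carbon to the neopentyl C4 aldehyde and eliminates to the E C4=C5 bond (C6=C7 keeps the E geometry of 16), and the acidic work-up hydrolyses the enol ether to the C14 acetyl group, which stays β because it is equatorial and trans to the C10 ethyl.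

Step 12
Reactants: 18 the hydroxy ketone
Product: 19 keto aldehyde (C16 = CHO; otherwise as 18)
Conditions: Dess–Martin periodinane, CH2Cl2, 0 °C → rt
Reagents that add atoms: none
Why: Dess–Martin oxidation takes the neopentyl primary alcohol to the aldehyde without touching the diene, and the quaternary C15 cannot epimerise.

Step 13
Reactants: 19 the keto aldehyde
Product: 20 keto acid (C16 = CO2H; otherwise as 18)
Conditions: NaClO2, NaH2PO4, 2-methylbut-2-ene, t-BuOH/H2O, rt
Reagents that add atoms: sodium chlorite, [Na+].[O-]Cl=O
Why: Pinnick oxidation (buffered chlorite with an alkene scavenger for HOCl) raises C16 to the carboxylic acid chemoselectively beside the ketone and the diene, so that C16 carries no C–H bond when the carbene is made.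

Step 14
Reactants: 20 the keto acid
Product: 21 allyl ester of 20 (key-step precursor)
Conditions: allyl bromide, K2CO3, DMF, rt
Reagents that add atoms: allyl bromide, C=CCBr
Why: O-alkylation of the carboxylate (SN2 on allyl bromide) is insensitive to the hindrance at C15, keeps the acidic proton away from the lithiated diazo reagent, and gives an ester that palladium-catalysed allyl transfer can later remove without hydrolysis.

Step 15
Reactants: 21 the keto allyl ester; 22 trimethylsilyldiazomethane
Product: 25 allyl ester of the target: trans-fused bicycle with the cyclopentene C10–C11(β-CH3)–C12=C13(CH3)–C14, via diazoalkene 23 (not isolated), via alkylidene carbene 24 (not isolated)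
Conditions: 22, n-BuLi, THF, –78 °C; then 21, –78 °C → rt
Reagents that add atoms: trimethylsilyldiazomethane 22, C[Si](C)(C)C=[N+]=[N-]
Why: Lithiated trimethylsilyldiazomethane adds to the C13 ketone, Peterson-type loss of Me3SiOLi gives diazoalkene 23, and loss of N2 leaves alkylidene carbene 24, whose divalent carbon is C12. This is the established cyclopentene synthesis by 1,5 C–H insertion of alkylidene carbenes generated from ketones in this way. The cyclopentene closes when C12 inserts into a C11–H bond of the C10 ethyl group through a six-centre transition state (C12, C13, C14, C10, C11, H), forming C11–C12 with retention at C11 while C12=C13 is already in place, and the ring is trans-fused because the alkylidene arm (β) and the ethyl group (α) are trans-diequatorial. C11 is the only new stereocentre and is set by the substrate: the hydrogen that reacts is the one that leaves the C11 methyl pointing away from the C9 methyl, that is β and cis to C10–H. The step needs selectivity for the secondary C11–H bonds over every other site within reach, and the substrate should secure it because the only other 1,5 C–H bonds are the primary ones of the C15 methyl (C16 is a hydrogen-free ester at this stage), the dienyl chain sits on the α face 1,3-trans to the arm, the in-plane equatorial arm cannot reach the π face of C8=C9, and the neopentyl ester carbonyl is far less electrophilic than the methyl ketone.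

Step 16
Reactants: 25 the allyl ester of the target
Product: 26 target acid CNP0200738.1
Conditions: Pd(PPh3)4 (5 mol %), morpholine, THF, rt
Reagents that add atoms: none
Why: Palladium-catalysed deallylation (Tsuji–Trost-type allyl transfer to morpholine through a π-allyl complex of divalent palladium) frees the hindered acid under neutral conditions that leave the diene and the five stereocentres untouched.

**Compound list**

1 | but-3-en-2-one (methyl vinyl ketone) | CC(=O)C=C | starting material
2 | 2-(triisopropylsilyloxy)buta-1,3-diene | C=CC(=C)O[Si](C(C)C)(C(C)C)C(C)C | intermediate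
3 | ethyl (E)-3-formylbut-2-enoate | CCOC(=O)/C=C(\C)C=O | starting material
4 | ethyl trans-6-formyl-6-methyl-3-(triisopropylsilyloxy)cyclohex-3-ene-1-carboxylate (C15: CH3 β, CHO α; C3: CO2Et β) | CCOC(=O)[C@@H]1CC(O[Si](C(C)C)(C(C)C)C(C)C)=CC[C@@]1(C)C=O | intermediate
5 | ethyl trans-6-(hydroxymethyl)-6-methyl-3-(triisopropylsilyloxy)cyclohex-3-ene-1-carboxylate (hydroxy ester, not isolated) | CCOC(=O)[C@@H]1CC(O[Si](C(C)C)(C(C)C)C(C)C)=CC[C@@]1(C)CO | intermediate
6 | cis-fused lactone 3a-methyl-6-(triisopropylsilyloxy)-3a,4,7,7a-tetrahydro-2-benzofuran-1(3H)-one (C15–CH3 β, C3–H β) | O=C1OC[C@]2(C)CC=C(O[Si](C(C)C)(C(C)C)C(C)C)C[C@H]12 | intermediate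
7 | cis-fused enone lactone 3a-methyl-3a,7a-dihydroisobenzofuran-1,6(3H,7H)-dione (C15–CH3 β, C3–H β) | O=C1OC[C@]2(C)C=CC(=O)C[C@H]12 | intermediate
8 | ethyl vinyl ether | C=COCC | starting material
9 | trimethylsilyl enol ether C9(OSiMe3)=C10 with C14 β-(1-ethoxyvinyl), cis-lactone | O=C1OC[C@]2(C)[C@@H](C(=C)OCC)C=C(O[Si](C)(C)C)C[C@H]12 | intermediate
10 | iodoethane | CCI | starting material
11 | C9 ketone with C14 β-(1-ethoxyvinyl) and C10 α-ethyl, cis-lactone | O=C1OC[C@]2(C)[C@@H](C(=C)OCC)[C@H](CC)C(=O)C[C@H]12 | intermediate
12 | enol triflate C9(OSO2CF3)=C8 of 11 | O=C1OC[C@]2(C)[C@@H](C(=C)OCC)[C@H](CC)C(OS(=O)(=O)C(F)(F)F)=C[C@H]12 | intermediate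
13 | C9-methyl cyclohexene lactone (C8=C9, C3–H β) | O=C1OC[C@]2(C)[C@@H](C(=C)OCC)[C@H](CC)C(C)=C[C@H]12 | intermediate
14 | C3 β-ethyl lactone (vicinal quaternary C3 and C15) | O=C1OC[C@]2(C)[C@@H](C(=C)OCC)[C@H](CC)C(C)=C[C@]12CC | intermediate
15 | lactol of 14 (C4 hemiacetal, anomer mixture) | OC1OC[C@]2(C)[C@@H](C(=C)OCC)[C@H](CC)C(C)=C[C@]12CC | intermediate
16 | diethyl [(E)-3-phenylprop-2-en-1-yl]phosphonate | CCOP(=O)(OCC)C/C=C/c1ccccc1 | starting material
17 | enol-ether dienyl alcohol (C3 α-dienyl, C16 hydroxymethyl, C14 β-(1-ethoxyvinyl); not isolated) | CC[C@]1(/C=C/C=C/c2ccccc2)C=C(C)[C@@H](CC)[C@H](C(=C)OCC)[C@@]1(C)CO | intermediate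
18 | hydroxy ketone (C14 β-acetyl, C10 α-ethyl, C15 β-methyl α-hydroxymethyl, C3 β-ethyl α-dienyl) | CC[C@]1(/C=C/C=C/c2ccccc2)C=C(C)[C@@H](CC)[C@H](C(C)=O)[C@@]1(C)CO | intermediate
19 | keto aldehyde (C16 = CHO) | CC[C@]1(/C=C/C=C/c2ccccc2)C=C(C)[C@@H](CC)[C@H](C(C)=O)[C@@]1(C)C=O | intermediate
20 | keto acid (C16 = CO2H) | CC[C@]1(/C=C/C=C/c2ccccc2)C=C(C)[C@@H](CC)[C@H](C(C)=O)[C@@]1(C)C(=O)O | intermediate
21 | allyl ester of 20 (key-step precursor) | CC[C@]1(/C=C/C=C/c2ccccc2)C=C(C)[C@@H](CC)[C@H](C(C)=O)[C@@]1(C)C(=O)OCC=C | intermediate
22 | trimethylsilyldiazomethane | C[Si](C)(C)C=[N+]=[N-] | starting material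
23 | diazoalkene from 21 (not isolated) | CC[C@]1(/C=C/C=C/c2ccccc2)C=C(C)[C@@H](CC)[C@H](C(C)=C=[N+]=[N-])[C@@]1(C)C(=O)OCC=C | intermediate
24 | alkylidene carbene, carbene carbon C12 (not isolated) | CC[C@]1(/C=C/C=C/c2ccccc2)C=C(C)[C@@H](CC)[C@H](C(C)=[C])[C@@]1(C)C(=O)OCC=C | intermediate
25 | allyl ester of the target (trans-fused bicyclic diene, C11–CH3 β) | CC[C@]1(/C=C/C=C/c2ccccc2)C=C(C)[C@H]2[C@H](C)C=C(C)[C@@H]2[C@@]1(C)C(=O)OCC=C | intermediate
26 | target acid CNP0200738.1 (route numbering 3S,10S,11R,14R,15R) | CC[C@]1(/C=C/C=C/c2ccccc2)C=C(C)[C@H]2[C@H](C)C=C(C)[C@@H]2[C@@]1(C)C(=O)O | target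

**Totals and risks**

Total step count: 16. Longest linear sequence: 16 steps (from 1).

The three steps most likely to fail:

Step 15. The basic lithiated diazo reagent may enolise the hindered methyl ketone instead of adding to it, so that ketone is returned; once the carbene forms, insertion into the C15 methyl may compete when the arm turns toward C15. Fallback, from 21 back to 25: Wittig chloromethylenation of the ketone (Ph3P=CHCl from (chloromethyl)triphenylphosphonium chloride and KN(SiMe3)2, THF) should give the 1-chloroalkene F10 as an E/Z mixture. KN(SiMe3)2 in Et2O then removes the vinylic proton and chloride (α-elimination), which generates the same alkylidene carbene without a nucleophilic addition to the ketone and should lead to 25 by the same insertion.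

Step 5. Transfer of the thermally fragile 1-alkoxyvinyl ligand to the neopentyl β-carbon C14 may be slow, so that cuprate decomposition, 1,2-addition or attack on the lactone takes over. Fallback, from 7 back to 19: a vinyl cuprate (vinylmagnesium bromide, CuBr·SMe2, Me3SiCl, THF, –78 °C) adds the more robust vinyl group to give the β-vinyl trimethylsilyl enol ether F1. The operations of steps 6 to 9 then give in turn the C10-ethyl vinyl ketone F2, the vinyl enol triflate F3, the C9-methyl vinyl lactone F4 and the C3-ethyl vinyl lactone F5. Tsuji–Wacker oxidation (PdCl2, CuCl, O2, DMF/H2O) turns the vinyl group into the methyl ketone lactone F6. iBu2AlH reduces lactone and ketone together to the lactol carbinol F7, olefination with 16 as in step 11 gives the dienyl diol F8, and Dess–Martin oxidation of both hydroxyl groups gives keto aldehyde 19.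

Step 9. C-alkylation of the hindered dienolate beside the quaternary C15 may be sluggish, so that proton return, O-alkylation or γ-attack takes over. Fallback, from 13 back to 14: the lithium dienolate of 13 (LiN(iPr)2, THF, –78 °C) is added to phenyl vinyl sulfone, a small and far more reactive acceptor than iodoethane (Michael addition, same β-face approach), to give the C3 2-(phenylsulfonyl)ethyl lactone F9. Reductive desulfonylation (Na/Hg, Na2HPO4, MeOH) then leaves the C3 ethyl group of 14.

Further compounds

F1 | step 5 | β-vinyl trimethylsilyl enol ether (C14 β-vinyl, C9(OSiMe3)=C10, cis-lactone) | O=C1OC[C@]2(C)[C@@H](C=C)C=C(O[Si](C)(C)C)C[C@H]12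
F2 | step 5 | C10-ethyl vinyl ketone (C14 β-vinyl, C10 α-ethyl, C9 ketone) | O=C1OC[C@]2(C)[C@@H](C=C)[C@H](CC)C(=O)C[C@H]12
F3 | step 5 | vinyl enol triflate (C9(OSO2CF3)=C8) | O=C1OC[C@]2(C)[C@@H](C=C)[C@H](CC)C(OS(=O)(=O)C(F)(F)F)=C[C@H]12
F4 | step 5 | C9-methyl vinyl lactone (C8=C9, C3–H β) | O=C1OC[C@]2(C)[C@@H](C=C)[C@H](CC)C(C)=C[C@H]12
F5 | step 5 | C3-ethyl vinyl lactone | O=C1OC[C@]2(C)[C@@H](C=C)[C@H](CC)C(C)=C[C@]12CC
F6 | step 5 | methyl ketone lactone (C14 β-acetyl) | O=C1OC[C@]2(C)[C@@H](C(C)=O)[C@H](CC)C(C)=C[C@]12CC
F7 | step 5 | lactol carbinol (C4 hemiacetal, C13 secondary alcohol, epimer mixtures) | OC1OC[C@]2(C)[C@@H](C(C)O)[C@H](CC)C(C)=C[C@]12CC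
F8 | step 5 | dienyl diol (C3 α-dienyl, C16 hydroxymethyl, C13 secondary alcohol) | CC[C@]1(/C=C/C=C/c2ccccc2)C=C(C)[C@@H](CC)[C@H](C(C)O)[C@@]1(C)CO
F9 | step 9 | C3 2-(phenylsulfonyl)ethyl lactone | O=C1OC[C@]2(C)[C@@H](C(=C)OCC)[C@H](CC)C(C)=C[C@]12CCS(=O)(=O)c1ccccc1
F10 | step 15 | 1-chloroalkene from 21 (C13=CHCl, E/Z mixture) | CC[C@]1(/C=C/C=C/c2ccccc2)C=C(C)[C@@H](CC)[C@H](C(C)=CCl)[C@@]1(C)C(=O)OCC=C
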